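A direct plan would condense 2,4-diformylphloroglucinol A1 with isovaleraldehyde A2 to the o-quinone methide A3, trap A3 in a hetero-Diels–Alder reaction with (−)-α-gurjunene A4 to give the aromadendrane-fused chroman A5, and then reorganise A5 with acid into the spiro[4.5]decene of the target. Its weakest steps would be:
- the cycloaddition, because the dienophile is a tetrasubstituted, cyclopropane-flanked alkene that must outrun self-condensation of A3 and offers no secured regio- or facial control;
- the acid-triggered skeletal reorganisation, because ionisation, cyclopropane opening, hydride shift, ring reclosure and ether return would have to run as one multi-branch cation cascade with many competing exits, and it alone would set C1 and C5.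

The route reads ring D as (−)-menthone and ring B as a reduced coumarin. The C6=C7 alkene is a latent ketone, so spiro C1 becomes the kinetic α-carbon of menthone (C6 carbonyl, C7 isopropyl carbon, C10 methyl stereocentre); O–C5–C4–C9′ is the lactone edge of a 4-isobutyldihydrocoumarin, with C9′ from asymmetric conjugate reduction and quaternary C4 from trans-selective enolate methylation. After the halves are joined at C5–C1, the key step closes ring C by spiro-alkylation (C1–C2) while reversible oxa-Michael exchange corrects C5, so C1 and C5 are set together under substrate control. Neither a quinone methide cycloaddition nor a cation rearrangement is needed, and the formyl groups arrive last.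

Key step: step 8

Atom labels: ring A = arene C1′–C6′ (C1′ carries C9′, C6′ the ring oxygen, C2′ and C4′ the other oxygens); ring B = O–C5–C4–C9′–C1′–C6′; ring C = C1–C2–C3–C4–C5; ring D = C1–C6–C7–C8–C9–C10 (C7 isopropyl, C10 methyl). In the coumarin intermediates C5 is the lactone carbonyl carbon, C4 the α-carbon and C9′ the β-carbon; in menthone C6 is the carbonyl carbon and C1 the α-CH2.

Assumption: (S)-DTBM-SEGPHOS is taken to give the (4R) lactone 4; if a test reduction shows the opposite sense, the (R) ligand would be used.

Remark: C7 is enolisable until step 9; C7 epimers of 11 and 13 converge at 14, and the SMILES show the menthone-derived epimer.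

Step 1
Reactants: 1 3,5-dimethoxyphenol; 2 ethyl 5-methyl-3-oxohexanoate
Product: 3 4-isobutyl-5,7-dimethoxycoumarin
Conditions: MeSO3H (neat), 0 °C → rt, 6 h; ice, filter
Reagents that add atoms: none
Why: Pechmann condensation (transesterification, ring closure of the ketone onto the position ortho to the phenol oxygen, dehydration) should give one coumarin because both ortho positions of the symmetric phenol are equivalent and doubly activated; no stereocentre is formed.

Step 2
Reactants: 3 4-isobutyl-5,7-dimethoxycoumarin
Product: 4 (4R)-4-isobutyl-5,7-dimethoxy-3,4-dihydrocoumarin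
Conditions: Cu(OAc)2·H2O (3 mol %), (S)-DTBM-SEGPHOS (3.3 mol %), (EtO)2MeSiH (3 equiv), t-BuOH (2 equiv), toluene, 0 °C → rt, 16 h; aq. NH4F
Reagents that add atoms: none
Why: Copper hydride-catalysed asymmetric conjugate reduction of a β,β-disubstituted unsaturated lactone, in which the ligand-bound monovalent copper hydride delivers hydride to one enantiotopic face of the β-carbon and so sets C9′, while t-BuOH protonates the copper enolate and releases the lactone rather than an over-reduced lactol.

Step 3
Reactants: 4 (4R)-4-isobutyl-5,7-dimethoxy-3,4-dihydrocoumarin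
Product: 5 (3R,4R)-3-(2-chloroethyl)-4-isobutyl-5,7-dimethoxy-3,4-dihydrocoumarin
Conditions: LiN(SiMe3)2 (1.1 equiv), THF, −78 °C, 45 min; ICH2CH2Cl (2 equiv), DMPU (3 equiv), −78 → −35 °C, 4 h
Reagents that add atoms: 1-chloro-2-iodoethane ClCCI
Why: Lactone enolate alkylation, in which iodide is displaced far faster than chloride so that the arm keeps its leaving group; the arm enters anti to the isobutyl group, but this centre is planarised again in step 4 and its configuration does not matter.

Step 4
Reactants: 5 (3R,4R)-3-(2-chloroethyl)-4-isobutyl-5,7-dimethoxy-3,4-dihydrocoumarin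
Product: 6 (3S,4S)-3-(2-chloroethyl)-4-isobutyl-5,7-dimethoxy-3-methyl-3,4-dihydrocoumarin
Conditions: LiN(i-Pr)2 (1.2 equiv), THF, −78 °C, 30 min; MeI (5 equiv), DMPU (3 equiv), −78 → −60 °C, 3 h; AcOH quench at −78 °C
Reagents that add atoms: iodomethane CI
Why: A second enolate alkylation creates quaternary C4: peri strain with the C2′ methoxy group holds the C9′ isobutyl group pseudo-axial over one face of the enolate, iodomethane attacks the other face, and methyl therefore ends trans and the chloroethyl arm cis to isobutyl as the target requires, while the low temperature keeps the γ-chloro enolate from closing to a cyclopropane or opening to a ketene.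

Step 5
Reactants: 6 (3S,4S)-3-(2-chloroethyl)-4-isobutyl-5,7-dimethoxy-3-methyl-3,4-dihydrocoumarin
Product: 8 (3S,4S)-3-(2-chloroethyl)-4-isobutyl-5,7-dimethoxy-3-methylchroman-2-yl acetate, via lactol aluminate 7 (not isolated)
Conditions: i-Bu2AlH (1.3 equiv), CH2Cl2, −78 °C, 1 h; then pyridine (4 equiv), DMAP (1.5 equiv), Ac2O (5 equiv), −78 → 0 °C; aq. Rochelle salt
Reagents that add atoms: acetic anhydride CC(=O)OC(C)=O
Why: Reductive acetylation of a lactone, in which the tetrahedral aluminium hemiacetal 7 is stable at −78 °C and is trapped by acetic anhydride before it can collapse to the aldehyde; the alkyl chloride and aryl ethers are inert, and the anomeric centre (a mixture) is lost in step 7.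

Step 6
Reactants: 9 (−)-menthone
Product: 10 (−)-menthone trimethylsilyl enol ether [(3R,6S)-3-methyl-6-isopropyl-1-(trimethylsilyloxy)cyclohex-1-ene]
Conditions: LiN(i-Pr)2 (1.1 equiv), THF, −78 °C, 1 h; Me3SiCl (1.3 equiv), −78 °C → rt; pentane, filter
Reagents that add atoms: chlorotrimethylsilane C[Si](C)(C)Cl
Why: Kinetic deprotonation removes a hydrogen from the unhindered CH2 (future C1) and not from the isopropyl-bearing carbon, and O-silylation fixes this regiochemistry; the C10 stereocentre is not touched.

Step 7
Reactants: 8 (3S,4S)-3-(2-chloroethyl)-4-isobutyl-5,7-dimethoxy-3-methylchroman-2-yl acetate; 10 (−)-menthone trimethylsilyl enol ether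
Product: 11 chroman ketone: menthone bonded through C1 to chroman C5 (epimers at C5 and C1)
Conditions: 10 (1.5 equiv), Me3SiOTf (0.2 equiv), CH2Cl2, −78 → −40 °C, 2 h; Et3N, aq. NaHCO3
Reagents that add atoms: none
Why: Mukaiyama-type addition of a silyl enol ether to a cyclic aryl oxocarbenium ion generated from the anomeric acetate (the logic of C-glycosylation) forms the C5–C1 bond; quaternary C4 prevents loss of a proton to a chromene, the enol ether is a better nucleophile than the dimethoxyarene of a second molecule, and C5 and C1 are formed without control, which is acceptable because step 8 equilibrates both.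

Step 8
Reactants: 11 chroman ketone (epimers at C5 and C1)
Product: 13 spiro ketone (rings A–D complete; C6 ketone; C9′/C4/C5/C1/C10 as in the target), via E-enone phenol 12 (not isolated)
Conditions: KOt-Bu (1.5 equiv), t-BuOH/THF 1:5 (0.02 M), 0 → 45 °C, 8 h
Reagents that add atoms: none
Why: KOt-Bu reversibly forms the C1 enolate of 11, which either expels the aryloxide (retro-oxa-Michael) to the E-enone phenoxide 12, which recloses by 6-exo-trig oxa-Michael addition, or displaces chloride at C2 in an irreversible 5-exo-tet C-alkylation, so all C5 and C1 epimers of 11 should drain through the fastest ring closure (Curtin–Hammett). The closest known reaction types are the spiroannulation of 2-substituted cyclohexanones by intramolecular enolate alkylation and Michael-initiated ring closure. Ring C closes by 5-exo-tet attack of C1 on C2 with the enolate double bond outside the new ring, and ring B is held or re-formed by the 6-exo-trig oxa-Michael step. C1 is controlled by the adjacent C10 methyl group, which sits pseudo-axial next to the substituted enolate carbon and sends C2 to the opposite face (the rule for alkylation of 2,3-disubstituted cyclohexanone enolates), so C2 ends trans and C5 cis to that methyl as in the target; C5 is controlled by C4, because only the epimer whose C5–C1 bond is cis to the C3–C2 arm can reach the chloride without a strained trans-fused bicycle. The step needs C- over O-alkylation and reaction at C1 rather than C7: attack by the enolate oxygen, by the C7 enolate or by the free aryloxide would each need a seven-membered ring, and C9′, C4 and C10 cannot epimerise under these conditions.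

Step 9
Reactants: 13 spiro ketone
Product: 14 C6=C7 enol triflate
Conditions: KN(SiMe3)2 (1.5 equiv), THF, −78 → −20 °C, 1 h; PhNTf2 (1.6 equiv), −78 → 0 °C
Reagents that add atoms: N-phenylbis(trifluoromethanesulfonimide) O=S(=O)(N(c1ccccc1)S(=O)(=O)C(F)(F)F)C(F)(F)F
Why: Enolate O-triflation; because C1 is quaternary the ketone has a single α-hydrogen (C7–H), so only the C6=C7 enol triflate can form, and the C7 centre together with any C7 epimers is erased.

Step 10
Reactants: 14 C6=C7 enol triflate
Product: 15 dimethyl ether of the deformyl target (C6=C7 alkene)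
Conditions: Pd(OAc)2 (5 mol %), PPh3 (10 mol %), HCO2H (3 equiv), n-Bu3N (4.5 equiv), DMF, 60 °C, 3 h
Reagents that add atoms: none
Why: Palladium-catalysed formate reduction of an enol triflate (oxidative addition to zerovalent palladium, formate exchange, loss of CO2, C–H reductive elimination) replaces the triflate by hydrogen at C6 without moving the double bond; no stereocentre is involved.

Step 11
Reactants: 15 dimethyl ether of the deformyl target
Product: 16 deformyl target (C2′ and C4′ free phenols)
Conditions: BBr3 (5 equiv), 2-methylbut-2-ene (10 equiv), CH2Cl2, −78 → −10 °C, 3 h; cannulate into ice-cold aq. NaHCO3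
Reagents that add atoms: none
Why: Boron tribromide cleavage of aryl methyl ethers by bromide attack at methyl; the ring B ether should survive because C5 is secondary and flanked by two quaternary carbons, which blocks both substitution and ionisation, and the alkene scavenger together with the inverse basic quench keeps HBr away from the C6=C7 double bond.

Step 12
Reactants: 16 deformyl target
Product: 18 CNP0121396.1 (target), via bis-iminium salt 17 (not isolated)
Conditions: POCl3 (4 equiv), DMF (8 equiv), MeCN, 0 °C → rt, 12 h; then H2O, 50 °C, 1 h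
Reagents that add atoms: N,N-dimethylformamide CN(C)C=O; water O
Why: Double Vilsmeier–Haack formylation; C3′ and C5′ are the only free ring positions and each is ortho or para to all three oxygen donors, the free phenols keep the ring reactive enough to take the second chloroiminium ion after the first, the isolated alkene is not attacked, and hydrolysis of 17 releases both aldehydes; no stereocentre is formed.

**Compound list**
1 | 3,5-dimethoxyphenol | COc1cc(O)cc(OC)c1 | starting material
2 | ethyl 5-methyl-3-oxohexanoate | CCOC(=O)CC(=O)CC(C)C | starting material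
3 | 4-isobutyl-5,7-dimethoxycoumarin [5,7-dimethoxy-4-(2-methylpropyl)-2H-chromen-2-one] | CC(C)Cc1cc(=O)oc2cc(OC)cc(OC)c12 | intermediate
4 | (4R)-4-isobutyl-5,7-dimethoxy-3,4-dihydrocoumarin (C9′ as in the target) | CC(C)C[C@H]1c2c(OC)cc(OC)cc2OC(=O)C1 | intermediate
5 | (3R,4R)-3-(2-chloroethyl)-4-isobutyl-5,7-dimethoxy-3,4-dihydrocoumarin (chloroethyl trans to isobutyl) | CC(C)C[C@H]1c2c(OC)cc(OC)cc2OC(=O)[C@@H]1CCCl | intermediate
6 | (3S,4S)-3-(2-chloroethyl)-4-isobutyl-5,7-dimethoxy-3-methyl-3,4-dihydrocoumarin (methyl trans and chloroethyl cis to isobutyl; the C4 descriptor differs from that of 4 only through substituent priorities) | CC(C)C[C@H]1c2c(OC)cc(OC)cc2OC(=O)[C@@]1(C)CCCl | intermediate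
7 | (3S,4S)-3-(2-chloroethyl)-4-isobutyl-5,7-dimethoxy-3-methylchroman-2-ol, both anomers, present in the flask as its diisobutylaluminium alkoxide | CC(C)C[C@H]1c2c(OC)cc(OC)cc2OC(O)[C@@]1(C)CCCl | intermediate
8 | (3S,4S)-3-(2-chloroethyl)-4-isobutyl-5,7-dimethoxy-3-methylchroman-2-yl acetate, both anomers | CC(C)C[C@H]1c2c(OC)cc(OC)cc2OC(OC(C)=O)[C@@]1(C)CCCl | intermediate
9 | (−)-menthone, (2S,5R)-5-methyl-2-(propan-2-yl)cyclohexan-1-one | CC(C)[C@@H]1CC[C@@H](C)CC1=O | starting material
10 | (−)-menthone trimethylsilyl enol ether, trimethyl{[(3R,6S)-3-methyl-6-(propan-2-yl)cyclohex-1-en-1-yl]oxy}silane | CC(C)[C@@H]1CC[C@@H](C)C=C1O[Si](C)(C)C | intermediate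
11 | chroman ketone: the (3S,4R)-3-(2-chloroethyl)-4-isobutyl-5,7-dimethoxy-3-methylchroman-2-yl group on the α-CH (C1) of menthone; epimers at C5 and C1; C9′, C4 and C10 fixed | CC(C)C[C@H]1c2c(OC)cc(OC)cc2OC(C3C(=O)[C@H](C(C)C)CC[C@H]3C)[C@@]1(C)CCCl | intermediate
12 | ring-opened E-enone phenol: menthone carrying at C1 an E-alkylidene (C5H=) whose C4 bears methyl, 2-chloroethyl and the (R)-C9′H(isobutyl)(2-hydroxy-4,6-dimethoxyphenyl) group; present as the potassium phenoxide | CC(C)C[C@@H](c1c(O)cc(OC)cc1OC)[C@](C)(CCCl)/C=C2/C(=O)[C@H](C(C)C)CC[C@H]2C | intermediate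
13 | spiro ketone: target skeleton with C6 ketone, C7–H, C2′/C4′ methyl ethers and no formyl groups; ring B cis-fused to ring C, C2 trans and C5 cis to the C10 methyl | CC(C)C[C@H]1c2c(OC)cc(OC)cc2O[C@@H]2[C@@]1(C)CC[C@@]21C(=O)[C@H](C(C)C)CC[C@H]1C | intermediate
14 | C6=C7 enol triflate of 13 | CC(C)C[C@H]1c2c(OC)cc(OC)cc2O[C@@H]2[C@@]1(C)CC[C@@]21C(OS(=O)(=O)C(F)(F)F)=C(C(C)C)CC[C@H]1C | intermediate
15 | deformyl target as its C2′,C4′ dimethyl ether (C6=C7 alkene; stereocentres as in the target) | CC(C)C[C@H]1c2c(OC)cc(OC)cc2O[C@@H]2[C@@]1(C)CC[C@@]21C=C(C(C)C)CC[C@H]1C | intermediate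
16 | deformyl target (C2′ and C4′ phenols, C3′ and C5′ unsubstituted) | CC(C)C[C@H]1c2c(O)cc(O)cc2O[C@@H]2[C@@]1(C)CC[C@@]21C=C(C(C)C)CC[C@H]1C | intermediate
17 | C3′,C5′-bis[(dimethyliminio)methyl] dichloride of 16 | CC(C)C[C@H]1c2c(O)c(C=[N+](C)C)c(O)c(C=[N+](C)C)c2O[C@@H]2[C@@]1(C)CC[C@@]21C=C(C(C)C)CC[C@H]1C.[Cl-].[Cl-] | intermediate
18 | CNP0121396.1: C9′ R (isobutyl), C4 S (methyl), C5 R (OCH), spiro C1 R, C10 R (methyl); C6=C7 with isopropyl on C7; ring A with two CHO and two OH | CC(C)C[C@H]1c2c(O)c(C=O)c(O)c(C=O)c2O[C@@H]2[C@@]1(C)CC[C@@]21C=C(C(C)C)CC[C@H]1C | target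

Total steps: 12. Longest linear sequence: 11 (steps 1–5 and 7–12; step 6 is a one-step branch).

Steps most likely to fail:

1. Step 8. C-alkylation at the crowded tertiary enolate carbon could be outrun by loss of HCl from the arm or by alkylation of the aryloxide, or the facial bias at C1 could be weaker than assumed. Ring C would then be closed by a reversible aldol addition instead of an alkylation. Setting out from 11, Kornblum oxidation (NaI, NaHCO3, DMSO, 100 °C) would turn the chloroethyl arm into the aldehyde F1. KOH in MeOH would close the spiro aldol F2 (5-exo-trig, thermodynamic control, same bias from the C10 methyl group). The C2 hydroxyl would then be removed by Barton–McCombie deoxygenation through the imidazolylthiocarbonyl derivative F3 (1,1′-thiocarbonyldiimidazole, DMAP, CH2Cl2; then n-Bu3SnH, AIBN, toluene, 90 °C), which returns to the route at 13.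

2. Step 2. Hydride transfer to C9′, which lies next to the peri methoxy group, could be slow or poorly face-selective. The centre would then be secured by resolution rather than by asymmetric catalysis. Setting out from 3, hydrogenation (H2, 5 bar, Pd/C, EtOAc/AcOH) would give the racemate of 4 and its enantiomer F4, and preparative chromatography on a chiral stationary phase (supercritical CO2/MeOH) would deliver 4, where the route is rejoined.

3. Step 11. Acid released during ether cleavage could add to or shift the C6=C7 double bond, or the second methyl ether could resist. The last two operations would then be inverted so that no strong acid meets the alkene. Setting out from 15, NBS (2.1 equiv, CH2Cl2, −40 °C) would give the dibromide F5. Double bromine–lithium exchange (t-BuLi, THF, −78 °C) and DMF would give the dialdehyde dimethyl ether F6. LiCl in DMF at 130 °C would then cleave the two methyl ethers, each now ortho and para to a formyl group, by chloride attack at methyl, which leads directly to 18 and bypasses 16.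

**Further compounds**
F1 | step 8 | aldehyde from 11 (arm CH2CH2Cl replaced by CH2CHO) | CC(C)C[C@H]1c2c(OC)cc(OC)cc2OC(C3C(=O)[C@H](C(C)C)CC[C@H]3C)[C@@]1(C)CC=O
F2 | step 8 | spiro aldol: 13 carrying a hydroxyl at C2 (either C2 epimer) | CC(C)C[C@H]1c2c(OC)cc(OC)cc2O[C@@H]2[C@@]1(C)CC(O)[C@@]21C(=O)[C@H](C(C)C)CC[C@H]1C
F3 | step 8 | O-(imidazol-1-ylthiocarbonyl) derivative of F2 | CC(C)C[C@H]1c2c(OC)cc(OC)cc2O[C@@H]2[C@@]1(C)CC(OC(=S)n3ccnc3)[C@@]21C(=O)[C@H](C(C)C)CC[C@H]1C
F4 | step 2 | (4S)-4-isobutyl-5,7-dimethoxy-3,4-dihydrocoumarin (enantiomer of 4) | CC(C)C[C@@H]1c2c(OC)cc(OC)cc2OC(=O)C1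
F5 | step 11 | C3′,C5′-dibromide of 15 | CC(C)C[C@H]1c2c(OC)c(Br)c(OC)c(Br)c2O[C@@H]2[C@@]1(C)CC[C@@]21C=C(C(C)C)CC[C@H]1C
F6 | step 11 | C2′,C4′ dimethyl ether of the target (C3′,C5′ dialdehyde) | CC(C)C[C@H]1c2c(OC)c(C=O)c(OC)c(C=O)c2O[C@@H]2[C@@]1(C)CC[C@@]21C=C(C(C)C)CC[C@H]1C
A1 | direct plan | 2,4-diformylphloroglucinol | O=Cc1c(O)cc(O)c(C=O)c1O
A2 | direct plan | isovaleraldehyde | CC(C)CC=O
A3 | direct plan | o-quinone methide from A1 and A2 | CC(C)C/C=C1/C(=O)C(C=O)=C(O)C(C=O)=C1O
A4 | direct plan | (−)-α-gurjunene | C[C@@H]1CC[C@@H]2[C@@H](C2(C)C)C3=C(CC[C@H]13)C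
A5 | direct plan | aromadendrane-fused chroman adduct | CC(C)C[C@H]1c2c(O)c(C=O)c(O)c(C=O)c2O[C@@]23[C@H]4[C@@H](CC[C@@H](C)[C@H]2CC[C@]31C)C4(C)C
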